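**Retrosynthetic overview**
1. Target 22 ← 15-O-PMB removal and 9-O-acetylation ← tetracycle 20, whose seven-membered ring is closed last through C9–C10 (cyclic enol ether onto the C9 aldehyde of 19).
2. The α-methylene lactone of 17 ← Pd cyclocarbonylation of homopropargylic alcohol 16 (C12 comes from CO).
3. Key bond C6–C7: aldehyde 8 + alkynyl oxirane 13. The electrophilic propargylic carbon C7 of 13 is turned into a nucleophilic allenylindium (a masked β-acyl carbanion of the later lactone) and added to the aldehyde carbon C6; this sets C6 and C7, and C8 is carried in from 13.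
4. 8 ← ozonolysis and lactol dehydration of bicyclo[3.3.0]octenol 5 ← transannular rearrangement of enantioenriched 1,3-cyclooctadiene monoepoxide 2; 13 ← Sharpless epoxidation of mono-silylated cis-butenediol.
5. Ring order: cyclopentane → bridging dihydropyran (enol ether) → methylene lactone → seven-membered ring.

Assumption: locants C1–C15 in names and reasons follow guaianolide numbering of the target (C1–C5 cyclopentane, C6–C10 rest of the seven-membered ring, C11–C13 methylene lactone, C14 enol-ether CH, C15 CH2O), and tributyl[(4-methoxybenzyloxy)methyl]stannane and the Bestmann–Ohira reagent are taken as purchasable reagents.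

The route is a paper design; none of it has been run.

**Main line**

Step 1
Reactants: 1 (1Z,3Z)-cycloocta-1,3-diene
Product: 2 (1R,8S)-9-oxabicyclo[6.1.0]non-2-ene
Conditions: (R,R)-N,N′-bis(3,5-di-tert-butylsalicylidene)-1,2-cyclohexanediaminomanganese chloride (4 mol %), NaOCl (aq, pH 11), 4-phenylpyridine N-oxide, CH2Cl2, 0 °C
Reagents that add atoms: sodium hypochlorite, [Na+].[O-]Cl
Why: Jacobsen–Katsuki epoxidation of a cis-conjugated diene gives the monoepoxide, the oxo-manganese species attacking the face set by the (R,R) ligand (sense taken by analogy with indene, where the (S,S) catalyst gives the (1S,2R) oxide); this fixes the centre that becomes C5 and, through step 2, C1.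

Step 2
Reactants: 2 (1R,8S)-9-oxabicyclo[6.1.0]non-2-ene
Product: 3 (1S,2S,5S)-bicyclo[3.3.0]oct-7-en-2-ol (cis-fused, endo OH)
Conditions: LiNEt2 (2.5 equiv), Et2O, reflux; NH4Cl (aq)
Reagents that add atoms: none
Why: α-Lithiation at the allylic oxirane carbon gives a carbenoid that inserts into the transannular C–H bond (Crandall–Whitesell epoxide rearrangement); the insertion is stereospecific, so the cis ring fusion (future C1 and C5) follows from the epoxide configuration.

Step 3
Reactants: 3 (1S,2S,5S)-bicyclo[3.3.0]oct-7-en-2-ol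
Product: 4 (1S,5S)-bicyclo[3.3.0]oct-7-en-2-one
Conditions: Dess–Martin periodinane, NaHCO3, CH2Cl2, 0 °C to rt
Reagents that add atoms: none
Why: Dess–Martin oxidation is non-basic, so the β,γ-alkene does not move into conjugation and the ring-fusion centres are untouched.

Step 4
Reactants: 4 (1S,5S)-bicyclo[3.3.0]oct-7-en-2-one
Product: 5 (1S,2S,5S)-2-{[(4-methoxybenzyl)oxy]methyl}bicyclo[3.3.0]oct-7-en-2-ol (OH endo, CH2OPMB exo)
Conditions: Bu3SnCH2OPMB, n-BuLi, THF, −78 °C; CeCl3; then 4, −78 °C; NH4Cl (aq)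
Reagents that add atoms: tributyl{[(4-methoxybenzyl)oxy]methyl}stannane, CCCC[Sn](CCCC)(CCCC)COCc1ccc(OC)cc1
Why: Tin–lithium exchange gives an α-alkoxymethyl-lithium (Still hydroxymethyl-anion equivalent) whose cerium-modified 1,2-addition occurs from the convex face of the cis-bicyclo[3.3.0] ketone, placing C15 exo and the C4 oxygen on the concave face (cis to the second ring), as the target requires.

Step 5
Reactants: 5 (1S,2S,5S)-2-{[(4-methoxybenzyl)oxy]methyl}bicyclo[3.3.0]oct-7-en-2-ol
Product: 7 (1S,5S,8R)-3-hydroxy-1-{[(4-methoxybenzyl)oxy]methyl}-2-oxabicyclo[3.2.1]octane-8-carbaldehyde (lactol, both C3 anomers), via hydroxy dialdehyde 6 (not isolated)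
Conditions: O3, CH2Cl2, −78 °C (stopped at the alkene end-point); Me2S, −78 °C to rt
Reagents that add atoms: ozone, [O-][O+]=O
Why: Ozonolysis cleaves the cyclopentene to the C6 and C14 aldehydes, and the tertiary C4 hydroxyl, cis to the CH2CHO arm, closes at once to the six-membered bridged lactol, which leaves only the C6 aldehyde free.

Step 6
Reactants: 7 lactol aldehyde
Product: 8 (1S,5S,8R)-1-{[(4-methoxybenzyl)oxy]methyl}-2-oxabicyclo[3.2.1]oct-3-ene-8-carbaldehyde
Conditions: MsCl, Et3N, CH2Cl2, −20 °C to rt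
Reagents that add atoms: none
Why: Mesylation of the lactol and elimination (glycal-type enol ether formation) gives the C10=C14 enol ether; C5 keeps its configuration because the formyl group syn to the unsaturated bridge is the less hindered epimer.

**Side branch (alkynyl oxirane)**

Step 7
Reactants: 9 (2Z)-but-2-ene-1,4-diol
Product: 10 (2Z)-4-{[tert-butyl(dimethyl)silyl]oxy}but-2-en-1-ol
Conditions: NaH (1.0 equiv), THF, 0 °C; TBSCl (1.0 equiv), 0 °C to rt
Reagents that add atoms: tert-butyldimethylsilyl chloride, CC(C)(C)[Si](C)(C)Cl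
Why: Monosilylation of a symmetric diol through its sparingly soluble mono-sodium alkoxide (McDougal protocol) gives the mono-TBS ether.

Step 8
Reactants: 10 (2Z)-4-{[tert-butyl(dimethyl)silyl]oxy}but-2-en-1-ol
Product: 11 [(2S,3R)-3-({[tert-butyl(dimethyl)silyl]oxy}methyl)oxiran-2-yl]methanol
Conditions: Ti(OiPr)4, L-(+)-diethyl tartrate, t-BuOOH, 4 Å MS, CH2Cl2, −20 °C
Reagents that add atoms: tert-butyl hydroperoxide, CC(C)(C)OO
Why: Sharpless asymmetric epoxidation of the Z-allylic alcohol with the L-(+)-tartrate gives the (2S,3R) cis-epoxide, which sets the future C8 (kept) and the C7 centre that is later inverted.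

Step 9
Reactants: 11 cis-epoxy alcohol
Product: 12 (2R,3R)-3-({[tert-butyl(dimethyl)silyl]oxy}methyl)oxirane-2-carbaldehyde
Conditions: Dess–Martin periodinane, NaHCO3, CH2Cl2, 0 °C
Reagents that add atoms: none
Why: Buffered Dess–Martin oxidation gives the cis-epoxy aldehyde without epimerizing the α-centre.

Step 10
Reactants: 12 cis-epoxy aldehyde
Product: 13 tert-butyl{[(2R,3S)-3-ethynyloxiran-2-yl]methoxy}dimethylsilane (cis)
Conditions: dimethyl (1-diazo-2-oxopropyl)phosphonate, K2CO3, MeOH, 0 °C
Reagents that add atoms: dimethyl (1-diazo-2-oxopropyl)phosphonate, CC(=O)C(=[N+]=[N-])P(=O)(OC)OC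
Why: Seyferth–Gilbert homologation in the Ohira–Bestmann variant converts the aldehyde into the terminal alkyne (future C11 and C13) at low temperature, keeping the cis-oxirane.

**Convergent part**

Step 11
Reactants: 8 bicyclic enol-ether aldehyde; 13 cis-alkynyl oxirane
Product: 15 (1S,2S,3S)-2-ethynyl-1-[(1S,5S,8S)-1-{[(4-methoxybenzyl)oxy]methyl}-2-oxabicyclo[3.2.1]oct-3-en-8-yl]-4-{[tert-butyl(dimethyl)silyl]oxy}butane-1,3-diol (C6 S, C7 S, C8 S), via allenylindium alkoxide 14 (not isolated)
Conditions: 13 (1.4 equiv), InI (1.5 equiv), Pd(PPh3)4 (5 mol %), THF/DMPU 4:1, 0 °C to rt; NH4Cl (aq)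
Reagents that add atoms: none
Why: Proposed new method: zerovalent palladium opens the alkynyl oxirane anti (SN2′) to an allenylpalladium alkoxide, InI reduces it to allenylindium 14, so the electrophilic propargylic carbon C7 becomes a nucleophile that adds to the aldehyde carbon C6 through a closed SE2′ transition state (net inversion at C7, anti C6-OH/C7, so reagent 13 controls C6 and C7 and delivers C8 with a free hydroxyl); the closest known reactions are the Marshall–Tamaru Pd/InI or Pd/Et2Zn propargylation with propargylic mesylates and the Pd/InI umpolung of vinyl oxiranes.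

Step 12
Reactants: 15 ethynyl 1,3-diol
Product: 16 8-O-angelate of 15 [(2Z)-2-methylbut-2-enoate on the C8 hydroxyl, C6 hydroxyl free]
Conditions: angelic acid, 2,4,6-trichlorobenzoyl chloride, Et3N, toluene, rt; then 15, DMAP, 40 °C
Reagents that add atoms: angelic acid, C/C=C(/C)C(=O)O
Why: Yamaguchi esterification acylates the C8 hydroxyl, which has a CH2 neighbour, in preference to the C6 hydroxyl flanked by two branched carbons, and the mixed anhydride does not isomerize angelate to tiglate.

Step 13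
Reactants: 16 homopropargylic alcohol angelate
Product: 17 (4S,5S)-α-methylene-γ-butyrolactone: 3-methylideneoxolan-2-one carrying at C5 the (1S,5S,8S)-1-(PMB-oxymethyl)-2-oxabicyclo[3.2.1]oct-3-en-8-yl group and at C4 the (1S)-1-(angeloyloxy)-2-(TBS-oxy)ethyl group
Conditions: PdCl2 (5 mol %), SnCl2 (5 mol %), PPh3 (10 mol %), CO (7 atm), MeCN, 70 °C
Reagents that add atoms: carbon monoxide, [C-]#[O+]
Why: Norton cyclocarbonylation of a homopropargylic alcohol (alkoxycarbonyl-palladium formation, syn addition across the alkyne, protonolysis) builds the methylene lactone on the C6 oxygen without touching C6 or C7, so the anti adduct gives the trans lactone.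

Step 14
Reactants: 17 silyl ether lactone
Product: 18 primary alcohol (C9-OH) of 17
Conditions: HF·pyridine, pyridine, THF, 0 °C
Reagents that add atoms: none
Why: Buffered fluoride desilylation removes the primary TBS group and leaves the enol ether, the esters and the PMB ether intact.

Step 15
Reactants: 18 primary alcohol
Product: 19 α-angeloyloxy aldehyde (C9 aldehyde)
Conditions: Dess–Martin periodinane, NaHCO3, CH2Cl2, 0 °C (used at once)
Reagents that add atoms: none
Why: Buffered Dess–Martin oxidation gives the configurationally fragile α-acyloxy aldehyde under neutral conditions.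

Step 16
Reactants: 19 aldehyde
Product: 20 (1R,4S,5S,6S,7S,8S,9S)-8-angeloyloxy-9-hydroxy-15-O-(4-methoxybenzyl) tetracycle (target skeleton with free 9α-OH)
Conditions: Me2AlCl (2 equiv), CH2Cl2, −78 °C
Reagents that add atoms: none
Why: Proposed new method: Me2AlCl activates and chelates the α-acyloxy aldehyde, the nucleophilic β-carbon C10 of the cyclic enol ether adds to C9 from its only reachable face (that of the C5 bridge), and the oxocarbenium ion loses H10 to an aluminium-bound methyl, restoring the C10=C14 enol ether; attack on the chelated aldehyde anti to C7 gives the 8,9-trans (9α) alcohol; the closest known reactions are Snider's Me2AlCl carbonyl-ene/Prins cyclizations and Mukaiyama-type enol-ether aldol additions.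

Step 17
Reactants: 20 9-hydroxy tetracycle
Product: 21 9-O-acetyl-15-O-(4-methoxybenzyl) tetracycle
Conditions: Ac2O, pyridine, DMAP (cat.), CH2Cl2, 0 °C
Reagents that add atoms: acetic anhydride, CC(=O)OC(C)=O
Why: DMAP-catalysed acetylation of the only free hydroxyl proceeds with retention at C9 under basic conditions that avoid ionization of the allylic position.

Step 18
Reactants: 21 PMB ether
Product: 22 target, (1R,4S,5S,6S,7S,8S,9S)-9-acetoxy-8-angeloyloxy-15-hydroxy-4,14-epoxyguaia-10(14),11(13)-dien-12,6-olide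
Conditions: DDQ, CH2Cl2/pH 7 buffer 10:1, 0 °C
Reagents that add atoms: none
Why: Oxidative PMB cleavage (hydride abstraction by DDQ, hydrolysis of the oxocarbenium ion) frees the C15 hydroxyl, in line with routine PMB removal in the presence of glycal-type enol ethers.

**Compound list**
1 | (1Z,3Z)-cycloocta-1,3-diene | C1=CC=CCCCC1 | starting material
2 | (1R,8S)-9-oxabicyclo[6.1.0]non-2-ene | O1[C@@H]2C=CCCCC[C@H]12 | intermediate
3 | (1S,2S,5S)-bicyclo[3.3.0]oct-7-en-2-ol | O[C@H]1CC[C@H]2CC=C[C@@H]12 | intermediate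
4 | (1S,5S)-bicyclo[3.3.0]oct-7-en-2-one | O=C1CC[C@H]2CC=C[C@@H]12 | intermediate
5 | (1S,2S,5S)-2-{[(4-methoxybenzyl)oxy]methyl}bicyclo[3.3.0]oct-7-en-2-ol | O[C@@]1(COCc3ccc(OC)cc3)CC[C@H]2CC=C[C@@H]12 | intermediate
6 | (1S,2R,3S)-2-formyl-1-{[(4-methoxybenzyl)oxy]methyl}-3-(2-oxoethyl)cyclopentan-1-ol (not isolated) | O[C@@]1(COCc2ccc(OC)cc2)CC[C@@H](CC=O)[C@H]1C=O | intermediate
7 | (1S,5S,8R)-3-hydroxy-1-{[(4-methoxybenzyl)oxy]methyl}-2-oxabicyclo[3.2.1]octane-8-carbaldehyde (anomers) | O=C[C@@H]1[C@H]2CC[C@]1(COCc3ccc(OC)cc3)OC(O)C2 | intermediate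
8 | (1S,5S,8R)-1-{[(4-methoxybenzyl)oxy]methyl}-2-oxabicyclo[3.2.1]oct-3-ene-8-carbaldehyde | O=C[C@@H]1[C@H]2CC[C@]1(COCc3ccc(OC)cc3)OC=C2 | intermediate
9 | (2Z)-but-2-ene-1,4-diol | OC/C=C\CO | starting material
10 | (2Z)-4-{[tert-butyl(dimethyl)silyl]oxy}but-2-en-1-ol | CC(C)(C)[Si](C)(C)OC/C=C\CO | intermediate
11 | [(2S,3R)-3-({[tert-butyl(dimethyl)silyl]oxy}methyl)oxiran-2-yl]methanol | OC[C@@H]1O[C@@H]1CO[Si](C)(C)C(C)(C)C | intermediate
12 | (2R,3R)-3-({[tert-butyl(dimethyl)silyl]oxy}methyl)oxirane-2-carbaldehyde | O=C[C@@H]1O[C@@H]1CO[Si](C)(C)C(C)(C)C | intermediate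
13 | tert-butyl{[(2R,3S)-3-ethynyloxiran-2-yl]methoxy}dimethylsilane | C#C[C@@H]1O[C@@H]1CO[Si](C)(C)C(C)(C)C | intermediate
14 | (aS)-allenyl(iodo)indium alkoxide, I–In–CH=C=CH–CH(O−)–CH2OTBS with (4S) carbinol centre, trivalent indium (not isolated) | [H]C([In+]I)=[C@]=C([H])[C@H]([O-])CO[Si](C)(C)C(C)(C)C | intermediate
15 | (1S,2S,3S)-2-ethynyl-1-[(1S,5S,8S)-1-{[(4-methoxybenzyl)oxy]methyl}-2-oxabicyclo[3.2.1]oct-3-en-8-yl]-4-{[tert-butyl(dimethyl)silyl]oxy}butane-1,3-diol | C#C[C@H]([C@H](O)CO[Si](C)(C)C(C)(C)C)[C@H](O)[C@@H]1[C@H]2CC[C@]1(COCc3ccc(OC)cc3)OC=C2 | intermediate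
16 | 3-O-[(2Z)-2-methylbut-2-enoyl] ester (C8 angelate) of 15, C6-OH free | C#C[C@H]([C@H](OC(=O)/C(C)=C\C)CO[Si](C)(C)C(C)(C)C)[C@H](O)[C@@H]1[C@H]2CC[C@]1(COCc3ccc(OC)cc3)OC=C2 | intermediate
17 | trans-(4S,5S)-3-methylideneoxolan-2-one with C5 = (1S,5S,8S)-1-(PMB-oxymethyl)-2-oxabicyclo[3.2.1]oct-3-en-8-yl and C4 = (1S)-1-(angeloyloxy)-2-(TBS-oxy)ethyl | C=C1C(=O)O[C@H]([C@@H]2[C@H]3CC[C@]2(COCc4ccc(OC)cc4)OC=C3)[C@H]1[C@H](OC(=O)/C(C)=C\C)CO[Si](C)(C)C(C)(C)C | intermediate
18 | desilylated 17: C4 side chain = (1S)-1-(angeloyloxy)-2-hydroxyethyl | C=C1C(=O)O[C@H]([C@@H]2[C@H]3CC[C@]2(COCc4ccc(OC)cc4)OC=C3)[C@H]1[C@H](OC(=O)/C(C)=C\C)CO | intermediate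
19 | aldehyde from 18: C4 side chain = (1S)-1-(angeloyloxy)-2-oxoethyl | C=C1C(=O)O[C@H]([C@@H]2[C@H]3CC[C@]2(COCc4ccc(OC)cc4)OC=C3)[C@H]1[C@H](OC(=O)/C(C)=C\C)C=O | intermediate
20 | (1R,4S,5S,6S,7S,8S,9S)-8-angeloyloxy-9-hydroxy-15-[(4-methoxybenzyl)oxy]-4,14-epoxyguaia-10(14),11(13)-dien-12,6-olide | C=C1C(=O)O[C@H]2[C@H]1[C@H](OC(=O)/C(C)=C\C)[C@@H](O)C1=CO[C@@]3(COCc4ccc(OC)cc4)CC[C@@H]1[C@@H]23 | intermediate
21 | 9-O-acetate of 20 | C=C1C(=O)O[C@H]2[C@H]1[C@H](OC(=O)/C(C)=C\C)[C@@H](OC(C)=O)C1=CO[C@@]3(COCc4ccc(OC)cc4)CC[C@@H]1[C@@H]23 | intermediate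
22 | (1R,4S,5S,6S,7S,8S,9S)-9-acetoxy-8-angeloyloxy-15-hydroxy-4,14-epoxyguaia-10(14),11(13)-dien-12,6-olide | C=C1C(=O)O[C@H]2[C@H]1[C@H](OC(=O)/C(C)=C\C)[C@@H](OC(C)=O)C1=CO[C@@]3(CO)CC[C@@H]1[C@@H]23 | target

**Step count**
Total: 18 steps. Longest linear sequence: 14 steps (steps 1–6 and 11–18, from cycloocta-1,3-diene); the side branch is 4 steps (7–10).

**Steps most likely to fail**

Step 11 (palladium/indium coupling of 8 with 13). The allenylpalladium alkoxide may isomerize before indium capture, and the aldehyde's own facial bias may oppose the reagent. Fallback: setting out from 13, a copper-catalysed anti-SN2′ borylative opening (B2pin2, CuCl, NaOt-Bu, Xantphos, MeOH, THF) gives the isolable, configurationally stable (aS)-allenylboronate F1. Its closed-transition-state propargylboration of 8 (toluene, 40 °C, then aqueous work-up) forms the same C6–C7 bond with the same anti sense and comes back to the route at 15.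

Step 16 (enol ether–aldehyde ring closure of 19). The Lewis acid may ionize the allylic C9 oxygen of the product or give the wrong C9 epimer. Fallback: setting out from 18, iodination of the enol ether β-carbon (N-iodosuccinimide, 2,6-lutidine, MeCN, 0 °C) gives the C10 vinyl iodide alcohol F2. Dess–Martin oxidation gives the iodo aldehyde F3, and an intramolecular Nozaki–Hiyama–Kishi reaction (CrCl2, NiCl2 cat., DMF/THF) closes the seven-membered ring under neutral conditions, coming back at 20.

Step 12 (site-selective angeloylation of diol 15). The C6 hydroxyl may compete, or the angelate may migrate. Fallback: setting out from 15, the cyclocarbonylation (PdCl2, SnCl2, PPh3, CO, MeCN, 70 °C) is run first, and the lactone is equilibrated (camphorsulfonic acid cat.) to the more stable trans-4,5-disubstituted isomer, the hydroxy lactone F4. F4 has a single free hydroxyl at C8, and its Yamaguchi angeloylation comes back at 17.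

Further compounds
F1 | step 11 | (aS)-allenylboronate, pinB–CH=C=CH–CH(OH)–CH2OTBS with (4S) carbinol centre | [H]C(B1OC(C)(C)C(C)(C)O1)=[C@]=C([H])[C@H](O)CO[Si](C)(C)C(C)(C)C
F2 | step 16 | C10-iodo enol ether analogue of alcohol 18 | C=C1C(=O)O[C@H]([C@@H]2[C@H]3CC[C@]2(COCc4ccc(OC)cc4)OC=C3I)[C@H]1[C@H](OC(=O)/C(C)=C\C)CO
F3 | step 16 | C10-iodo enol ether analogue of aldehyde 19 | C=C1C(=O)O[C@H]([C@@H]2[C@H]3CC[C@]2(COCc4ccc(OC)cc4)OC=C3I)[C@H]1[C@H](OC(=O)/C(C)=C\C)C=O
F4 | step 12 | hydroxy lactone: 17 with free C8 hydroxyl in place of the angelate | C=C1C(=O)O[C@H]([C@@H]2[C@H]3CC[C@]2(COCc4ccc(OC)cc4)OC=C3)[C@H]1[C@H](O)CO[Si](C)(C)C(C)(C)C
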